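## Structural features

The target contains three rings: a 2,3-dihydrobenzofuran whose benzene ring is fully substituted (C3a and C7a in the furan ring, hydroxyls on C4 and C6, the 2-methylbutanoyl ketone on C5, a methylene on C7) and a 6'-ethyl-4'-hydroxy-5'-methyl-2-pyranone, joined only through the C7–CH2–C3' bridge. There are two stereocentres and they are far apart: C2 (R), an oxygen-bearing allylic methine that carries the isopropenyl group next to the benzylic C3 methylene, and the α-carbon of the acyl chain (R); neither can control the other, so each is introduced on its own. The fragile points are the enolisable α-carbon of the aryl ketone, the isopropenyl group together with the allylic C2–O1 aryl ether bond (strong acid, metal hydrides and zerovalent palladium would isomerise or ionise them), the oxidation-prone acylphloroglucinol nucleus, and the methylene bridge between two vinylogous acids, which can scramble by retro-Michael reaction. The aromatic core is a disguised phloroglucinol, so its three oxygens (one ether, two phenols) and its two free ring carbons (C5, C7) must be told apart. The real difficulty is C2, a lone stereocentre with no neighbouring functional group in the target from which it could be derived. The key step exploits the adjacency of C2 and C3 in the dihydrofuran: with that bond opened, C2 is the OCH2 carbon of a methallyl aryl ether on O1, whose two enantiotopic hydrogens are both allylic and α to oxygen and stand in a 1,5 relationship (through C7a and C3a) to a carbene centre on C3.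

## Logic of the disconnections

**27 to 21 and 25.** The first cut removes the bridging methylene, that is the bonds C7–CH2 and CH2–C3'. Both partners are vinylogous acids whose nucleophilic carbons can be joined by a one-carbon iminium electrophile, so this is the natural seam; it divides 27 into a chiral half (21) and an achiral half (25) of similar size. The forward step must deliver the methylene directionally so that no symmetrical dimer forms, must find C7 as the only free ring carbon of 21, and must be mild enough for the ketone α-centre.

**21 to 20, then to 15 and 18.** The two phenols are masked as methoxymethyl ethers (20) and the bond C5–C(=O) is cut. C5 lies between the two acetal oxygens, the position most favoured for directed lithiation (19), and the acyl group with its stereocentre then comes unchanged from the chiral-pool acid 16 via 18. The gain is removal of the second stereocentre and five carbons. The demand is lithiation at C5 and not C7, acyl transfer without enolisation, and deprotection by dilute acid that spares the isopropenyl group.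

**15 to 13, 11 and 9.** In 15 nothing activates C2, so a carboxyl group is put back on C3 as a traceless handle (C3–H becomes C3–CO2H in 13). With an ester on C3 (9), the C2–C3 bond becomes the product of a carbene insertion. The protecting groups are exchanged on the way back (13 from 11 from 9) because the groups that direct lithiation in 15 are not inert toward a carbene. The forward demand is excision of the carboxyl carbon without disturbing C2 or the alkene, which points to a radical decarboxylation and away from metal-hydride or aldehyde intermediates.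

**9 to 8.** The bond C2–C3 is cut. Ring and both stereocentres disappear and an achiral, open-chain diazo ester remains; this is the strategic simplification. The forward step must choose one of two enantiotopic hydrogens, must prefer C–H insertion to addition across the methallyl double bond, and must find no second reactive site on the other ortho substituent; hence silyl ethers on the ring oxygens in 8.

**8 to 7, to 4 and 5, to 3 and 1.** The C=N2 group is traced to the CH2 of arylacetate 7 (diazo transfer). Ester 7 is cut at the O–CH2 bond of the methallyl ether and at the ester C–O bond, leading to lactone 4 and chloride 5. Lactone 4 ties one of three otherwise equivalent phloroglucinol oxygens to the acetic acid side chain, so that oxygen (the future O1) is distinguished without any selective protection. Lactone 4 comes from 3 by silylation, and 3 from 1 by ether cleavage. The demand is that the ring-opened phenoxide is alkylated before it relactonises and that the silyl ethers survive methoxide and DBU.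

**25 to 23 and 24, then to 22.** The pyranone is cut at C4'–C5' and O1'–C2', giving a three-carbon bis-electrophile (24) and the silyl enol ether (23) of the symmetrical ketone 22. Symmetry of 22 removes any regiochemical question.

**18 to 16.** The amide C–N bond is cut back to the acid; the only demand is activation that does not enolise the α-centre.

## Other disconnections considered

**Alternative 1:** The cut goes through three bonds of the benzene ring (C3a–C7a, C4–C5, C6–C7), so arene and dihydrofuran are assembled together. In the forward sense a rhodium catalyst such as RhCl(PPh3)3 would join the tethered diyne A2 (an ethynyl ether on O1, a tert-butoxyalkyne on C3) with the alkoxy ynone A3 in a [2+2+2] cycloaddition to give A1.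
- In its favour: it is the most convergent plan. A1 already carries the C5 acyl group with its stereocentre and both oxygens, so there is no phloroglucinol desymmetrisation, no C5 lithiation, no C3 control group to excise and no protecting-group exchange. On step economy after the key step it is better than the chosen plan.
- On C2 the plans are equals in principle: the stereocentre must be made enantioselectively in either case, here in the alcohol from which A2 is built, with the small advantage that it is fixed before the strategic step.
- Against it here: A2 is an allyl alkynyl ether (O1 sits on the allylic carbon C2), a class expected to undergo [3,3]-sigmatropic rearrangement to a ketene well below room temperature. All three alkynes are ynol ethers, the tert-butyl ones prone to loss of isobutene. The orientation of A3 is governed only by alkyne polarisation, and the wrong one would put the acyl group on C6. The tert-butyl ethers need acid strong enough to endanger the isopropenyl group.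
- Comparison: the chosen plan rests on one selective elementary step on a stable, easily made precursor; the alternative rests on the survival of its precursors. Making A2 and A3 is estimated to cost about as many steps as are saved after A1.

**Alternative 2:** The cut is in the pyranone (C3'–C4', O1'–C2'). The bridging methylene is kept and appears as C4 of the dihydrocoumarin A5, in which O6 and C7 of the dihydrobenzofuran are tied by a C(=O)CH2CH2 unit. Forward, the silyl ketene acetal of A5 is heated with dioxinone A6; the acylketene released by loss of acetone adds as a four-atom oxa-diene across the ketene acetal, and loss of silyl with cleavage of the aryl ester bond gives A4 with the C6 phenol free.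
- In its favour: the bridge is in place before the pyranone exists, so symmetrical dimers cannot form; at that bond it is better than the chosen plan. The acylketene step is thermal and reagent-free, and A6 is at least the equal of 25 in accessibility. O4 and O6 emerge differentiated.
- Against it here: it creates neither C2 nor the dihydrofuran, so a method such as the chosen insertion is still needed to reach A5, and A5 needs an extra annulation across O6/C7. A4 still lacks the C5 acyl group. Acylating after the pyranone means working between a free phenol and a MOM ether in the presence of an acidic 4-hydroxypyranone, where directed lithiation is unavailable and Friedel–Crafts conditions threaten the isopropenyl ether.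
- Comparison: structurally it is complementary, addressing the other half of the molecule. Mechanistically the ring formation is expected to be reliable. In step economy it is judged poorer, because placing the pyranone before the acyl group forces a difficult late acylation.

**Alternative 3:** The cut removes C3–C3a and O1–C7a, so the dihydrofuran is formed on an intact arene. Forward, palladium/norbornene cooperative catalysis (Pd(OAc)2, a phosphine, norbornene) would couple aryl iodide A9, whose second ortho position C7 is blocked by a protected hydroxymethyl group, with enantiopure epoxide A8. The C3a–H bond is alkylated by the epoxide CH2 and the alkoxide closes onto C7a, giving A7.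
- In its favour: C2 is bought with the epoxide and never touched, so no enantio-determining step is needed; on certainty of configuration it is better than the chosen plan. Two bonds form in one step without a diazo compound. C7 already carries the one-carbon unit, which after deprotection could couple with 25 through an ortho-quinone methide, the equal of the Mannich route. There is no C3 group to excise.
- Against it here: the C–H bond to be palladated at C3a is flanked by the C4 MOM ether, the hindered case for this chemistry, on a very electron-rich arene. A9 cannot come from a symmetrical phloroglucinol derivative because C7a bears iodine, so it needs regiocontrolled halogenation and formylation. After the key step the silyl ether must be removed and the tertiary alcohol dehydrated regioselectively to the isopropenyl group, two extra steps with their own selectivity issue.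
- Comparison: structurally it is a direct route to the ring and superior in stereochemical certainty. Mechanistically it trades the insertion/cyclopropanation question for a hindered palladation and a regioselective dehydration. The step count is estimated to be similar; the chosen plan is kept for its single, strongly simplifying C2–C3 bond formation from an achiral precursor made in four steps.

Key step: step 5

**Assumptions**
- Compound 1 is taken to be a purchasable catalogue chemical.
- Rh2(S-PTTL)4 denotes dirhodium tetrakis[N-phthaloyl-(S)-tert-leucinate]. The S ligand is assumed to deliver 2R by analogy with 2-aryl cases of the same CIP ranking; if the sense proves opposite, the R-configured catalyst is used.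
- The two ring oxygens of precursor 8 and product 9 carry triisopropylsilyl groups in place of acetal ethers. An ortho O–CH2–O group would offer the carbene a second 1,5 C–H site and a basic oxygen; the bond formed, the ring closed and the carbon skeletons are unchanged. The cis product has the descriptors 2R,3S.
- Acids 11–14 are drawn trans at C3; any C3 epimer mixture serves equally, since C3 becomes CH2 in step 8.

## Route

Step 1
Reactants: 1 2-(2,4,6-trimethoxyphenyl)acetic acid
Product: 3 4,6-dihydroxybenzofuran-2(3H)-one, via 2-(2,4,6-trihydroxyphenyl)acetic acid 2 (not isolated)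
Conditions: BBr3 (4.5 equiv), CH2Cl2, −78 °C → rt; H2O; then p-TsOH (cat.), toluene–dioxane, reflux (−H2O)
Reagents that add atoms: none
Why: Boron tribromide cleaves the three aryl methyl ethers (Lewis acid-assisted dealkylation) and the 2-hydroxyarylacetic acid then lactonises under acid catalysis. By symmetry either ortho hydroxyl gives the same five-membered lactone, which sets one phloroglucinol oxygen apart from the other two.

Step 2
Reactants: 3 4,6-dihydroxybenzofuran-2(3H)-one
Product: 4 4,6-bis[(triisopropylsilyl)oxy]benzofuran-2(3H)-one
Conditions: TIPSCl (2.4 equiv), imidazole (5 equiv), DMF, 0 °C → rt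
Reagents that add atoms: chlorotri(propan-2-yl)silane, CC(C)[Si](Cl)(C(C)C)C(C)C
Why: Standard silylation of phenols with a silyl chloride and imidazole. The bulky silyl ethers tolerate the bases of steps 3 and 4 and offer neither a C–H bond nor a basic oxygen within reach of the later carbene.

Step 3
Reactants: 4 4,6-bis[(triisopropylsilyl)oxy]benzofuran-2(3H)-one; 5 3-chloro-2-methylprop-1-ene
Product: 7 methyl 2-{2-[(2-methylprop-2-en-1-yl)oxy]-4,6-bis[(triisopropylsilyl)oxy]phenyl}acetate, via sodium 2-(2-methoxy-2-oxoethyl)-3,5-bis[(triisopropylsilyl)oxy]phenolate 6 (not isolated)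
Conditions: NaOMe (1.05 equiv), MeOH–THF, 0 °C; then 5 (1.5 equiv), DMF, 40 °C
Reagents that add atoms: sodium methoxide, C[O-].[Na+]
Why: Methoxide opens the aryl ester (transesterification) to phenoxide 6, which is O-alkylated by the allylic chloride (Williamson ether synthesis). Trapping in the same flask prevents relactonisation, and the lactone oxygen becomes the future O1.

Step 4
Reactants: 7 methyl 2-{2-[(2-methylprop-2-en-1-yl)oxy]-4,6-bis[(triisopropylsilyl)oxy]phenyl}acetate
Product: 8 methyl 2-diazo-2-{2-[(2-methylprop-2-en-1-yl)oxy]-4,6-bis[(triisopropylsilyl)oxy]phenyl}acetate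
Conditions: p-ABSA (1.5 equiv), DBU (2 equiv), MeCN, 0 °C → rt
Reagents that add atoms: 4-acetamidobenzenesulfonyl azide, CC(=O)Nc1ccc(cc1)S(=O)(=O)N=[N+]=[N-]
Why: Regitz diazo transfer: the DBU-generated ester enolate attacks the terminal nitrogen of the sulfonyl azide and the adduct collapses to the diazo ester and the sulfonamide. Aryl triisopropylsilyl ethers are stable to DBU in dry acetonitrile.

Step 5
Reactants: 8 methyl 2-diazo-2-{2-[(2-methylprop-2-en-1-yl)oxy]-4,6-bis[(triisopropylsilyl)oxy]phenyl}acetate
Product: 9 methyl (2R,3S)-2-(prop-1-en-2-yl)-4,6-bis[(triisopropylsilyl)oxy]-2,3-dihydrobenzofuran-3-carboxylate (cis)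
Conditions: Rh2(S-PTTL)4 (1 mol %), toluene (0.02 M), 4 Å MS, −60 → −20 °C
Reagents that add atoms: none
Why: The dirhodium carboxylate attacks the diazo carbon of 8, nitrogen leaves and an electrophilic rhodium carbene with an aryl donor and an ester acceptor forms at the future C3. The carbene inserts into one of the two enantiotopic OCH2 hydrogens through a concerted, asynchronous three-centre transition state, hydrogen moving to C3 as C2–C3 forms; the closest known reaction type is the dirhodium carboxylate-catalysed enantioselective intramolecular 1,5 C–H insertion of ortho-alkoxy aryldiazoacetates into ether α-C–H bonds, which gives 2,3-dihydrobenzofuran-3-carboxylates. The dihydrofuran closes by 1,5 insertion, the five ring atoms being the carbene carbon, C3a, C7a, O1 and the OCH2 carbon. C2 is set under catalyst control, the chiral pocket of the N-phthaloyl-tert-leucinate ligands deciding which enantiotopic hydrogen reaches the carbene. C3 is set by the transition-state geometry, which places ester and isopropenyl cis; it is erased in step 8, so its level of control does not matter. The step needs insertion to outrun cyclopropanation of the 1,1-disubstituted alkene: the C–H bond is doubly activated (allylic and α to oxygen), cyclopropanation would have to build two adjacent quaternary carbons in a cyclopropane-fused chromane, the two ortho substituents twist the aryl ring so that OCH2 is held over the carbene carbon, and low temperature with a bulky catalyst favours the more ordered insertion. The step also needs the other ortho substituent to stay out of the reaction, which the silyl ether secures because it has no hydrogen in 1,5 position and no ylide-forming oxygen.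

Step 6
Reactants: 9 methyl (2R,3S)-2-(prop-1-en-2-yl)-4,6-bis[(triisopropylsilyl)oxy]-2,3-dihydrobenzofuran-3-carboxylate
Product: 11 (2R,3R)-4,6-dihydroxy-2-(prop-1-en-2-yl)-2,3-dihydrobenzofuran-3-carboxylic acid, via methyl (2R,3S)-4,6-dihydroxy-2-(prop-1-en-2-yl)-2,3-dihydrobenzofuran-3-carboxylate 10 (not isolated)
Conditions: TBAF (2.5 equiv), THF, 0 °C; then LiOH·H2O (6 equiv), MeOH–H2O, 45 °C, Ar; pH 3 work-up
Reagents that add atoms: lithium hydroxide, [Li+].[OH-]
Why: Fluoride cleaves both aryl silyl ethers and hydroxide then saponifies the methyl ester. C3 should epimerise through the ester enolate to the less crowded trans arrangement, which is immaterial; C2 carries no acidic hydrogen and stays as set.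

Step 7
Reactants: 11 (2R,3R)-4,6-dihydroxy-2-(prop-1-en-2-yl)-2,3-dihydrobenzofuran-3-carboxylic acid
Product: 13 (2R,3R)-4,6-bis(methoxymethoxy)-2-(prop-1-en-2-yl)-2,3-dihydrobenzofuran-3-carboxylic acid, via methoxymethyl (2R,3R)-4,6-bis(methoxymethoxy)-2-(prop-1-en-2-yl)-2,3-dihydrobenzofuran-3-carboxylate 12 (not isolated)
Conditions: MOMCl (4 equiv), i-Pr2NEt (6 equiv), CH2Cl2, 0 °C → rt; then LiOH (aq), THF–MeOH, 0 °C; pH 4–5 work-up
Reagents that add atoms: chloro(methoxy)methane, COCCl; lithium hydroxide, [Li+].[OH-]
Why: Both phenols and the carboxylate are alkylated by the chloromethyl ether (Williamson-type O-alkylation). The methoxymethyl ester is an activated acylal that aqueous hydroxide hydrolyses within minutes, leaving the two aryl acetal ethers that will direct metalation to C5.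

Step 8
Reactants: 13 (2R,3R)-4,6-bis(methoxymethoxy)-2-(prop-1-en-2-yl)-2,3-dihydrobenzofuran-3-carboxylic acid
Product: 15 (R)-4,6-bis(methoxymethoxy)-2-(prop-1-en-2-yl)-2,3-dihydrobenzofuran, via 2-thioxopyridin-1(2H)-yl (2R,3R)-4,6-bis(methoxymethoxy)-2-(prop-1-en-2-yl)-2,3-dihydrobenzofuran-3-carboxylate 14 (not isolated)
Conditions: 1-hydroxypyridine-2(1H)-thione, DCC, DMAP (cat.), CH2Cl2, 0 °C, dark; then t-BuSH (20 equiv), hν (visible), rt
Reagents that add atoms: none
Why: Barton decarboxylation: carbodiimide coupling gives the O-acyl thiohydroxamate 14, and light starts a radical chain in which the acyloxy radical loses CO2 and the benzylic C3 radical takes hydrogen from the thiol. C2 is not involved, and no metal hydride or aldehyde is present that could isomerise or add to the isopropenyl group.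

Step 9
Reactants: 16 (R)-2-methylbutanoic acid
Product: 18 (R)-N-methoxy-N,2-dimethylbutanamide, via (R)-1-(1H-imidazol-1-yl)-2-methylbutan-1-one 17 (not isolated)
Conditions: CDI (1.1 equiv), CH2Cl2, 0 °C → rt; then MeNH(OMe)·HCl (1.2 equiv), rt
Reagents that add atoms: N,O-dimethylhydroxylamine hydrochloride, CNOC.Cl
Why: Weinreb amide formation through the acyl imidazole; the near-neutral conditions do not enolise the α-stereocentre.

Step 10
Reactants: 15 (R)-4,6-bis(methoxymethoxy)-2-(prop-1-en-2-yl)-2,3-dihydrobenzofuran; 18 (R)-N-methoxy-N,2-dimethylbutanamide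
Product: 20 (R)-1-[(R)-4,6-bis(methoxymethoxy)-2-(prop-1-en-2-yl)-2,3-dihydrobenzofuran-5-yl]-2-methylbutan-1-one, via [(R)-4,6-bis(methoxymethoxy)-2-(prop-1-en-2-yl)-2,3-dihydrobenzofuran-5-yl]lithium 19 (not isolated)
Conditions: n-BuLi (1.2 equiv), THF, −20 → 0 °C; then 18 (1.5 equiv), −78 °C → rt; aq. NH4Cl
Reagents that add atoms: none
Why: Directed ortho-metalation: C5–H lies between two acetal ethers that both coordinate lithium, so it is removed in preference to C7–H (one acetal ether and the ring ether). The aryllithium adds to the Weinreb amide to give a chelated tetrahedral intermediate that releases the ketone only on work-up, so neither over-addition nor enolisation of the α-stereocentre should occur.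

Step 11
Reactants: 20 (R)-1-[(R)-4,6-bis(methoxymethoxy)-2-(prop-1-en-2-yl)-2,3-dihydrobenzofuran-5-yl]-2-methylbutan-1-one
Product: 21 (R)-1-[(R)-4,6-dihydroxy-2-(prop-1-en-2-yl)-2,3-dihydrobenzofuran-5-yl]-2-methylbutan-1-one
Conditions: HCl (1.25 M in MeOH), rt
Reagents that add atoms: none
Why: Acid-catalysed acetal exchange (methanolysis of the aryl MOM ethers), assisted by the ortho carbonyl. Dilute acid at room temperature is chosen to spare the isopropenyl group, the allylic C2–O1 ether and the ketone α-centre.

Step 12
Reactants: 22 pentan-3-one
Product: 23 (Z)-trimethyl(pent-2-en-3-yloxy)silane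
Conditions: TMSOTf (1.1 equiv), Et3N (1.3 equiv), CH2Cl2, 0 °C
Reagents that add atoms: trimethylsilyl trifluoromethanesulfonate, C[Si](C)(C)OS(=O)(=O)C(F)(F)F
Why: Soft enolisation: the silyl triflate activates the ketone and triethylamine removes an α-proton. The ketone is symmetrical, so there is no regiochemical question, and the enol ether geometry (mainly Z expected) is immaterial.

Step 13
Reactants: 23 (Z)-trimethyl(pent-2-en-3-yloxy)silane; 24 malonyl dichloride
Product: 25 6-ethyl-4-hydroxy-5-methyl-2H-pyran-2-one
Conditions: 24 (1.0 equiv), Et2O, −78 °C → rt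
Reagents that add atoms: none
Why: Mukaiyama-type C-acylation of the silyl enol ether by one acid chloride of 24 gives a 1,3-diketone, whose enol oxygen is acylated by the second acid chloride to close the pyranone. Tautomerisation gives the 4-hydroxy form.

Step 14
Reactants: 21 (R)-1-[(R)-4,6-dihydroxy-2-(prop-1-en-2-yl)-2,3-dihydrobenzofuran-5-yl]-2-methylbutan-1-one; 25 6-ethyl-4-hydroxy-5-methyl-2H-pyran-2-one
Product: 27 (R)-6-ethyl-4-hydroxy-3-({(R)-4,6-dihydroxy-5-[(R)-2-methylbutanoyl]-2-(prop-1-en-2-yl)-2,3-dihydrobenzofuran-7-yl}methyl)-5-methyl-2H-pyran-2-one, via (R)-1-{(R)-7-[(dimethylamino)methyl]-4,6-dihydroxy-2-(prop-1-en-2-yl)-2,3-dihydrobenzofuran-5-yl}-2-methylbutan-1-one 26 (not isolated)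
Conditions: Eschenmoser's salt (1.05 equiv), MeCN, 0 °C → rt; then 25 (1.5 equiv), 65 °C
Reagents that add atoms: N,N-dimethylmethyleneiminium iodide, C=[N+](C)C.[I-]
Why: Mannich reaction at C7, the only unsubstituted phenol-activated ring carbon of 21, gives 26. On warming it loses dimethylamine to an ortho-quinone methide that is trapped by Michael addition of C3' of 25; because 25 never meets the iminium salt, the symmetrical bis-pyranone cannot form directly.

## Compound list

1 | 2-(2,4,6-trimethoxyphenyl)acetic acid | COc1cc(OC)c(CC(=O)O)c(OC)c1 | starting material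
2 | 2-(2,4,6-trihydroxyphenyl)acetic acid | OC(=O)Cc1c(O)cc(O)cc1O | intermediate (not isolated)
3 | 4,6-dihydroxybenzofuran-2(3H)-one | O=C1Cc2c(O)cc(O)cc2O1 | intermediate
4 | 4,6-bis[(triisopropylsilyl)oxy]benzofuran-2(3H)-one | O=C1Cc2c(O[Si](C(C)C)(C(C)C)C(C)C)cc(O[Si](C(C)C)(C(C)C)C(C)C)cc2O1 | intermediate
5 | 3-chloro-2-methylprop-1-ene | C=C(C)CCl | starting material
6 | sodium 2-(2-methoxy-2-oxoethyl)-3,5-bis[(triisopropylsilyl)oxy]phenolate | COC(=O)Cc1c([O-])cc(O[Si](C(C)C)(C(C)C)C(C)C)cc1O[Si](C(C)C)(C(C)C)C(C)C.[Na+] | intermediate (not isolated)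
7 | methyl 2-{2-[(2-methylprop-2-en-1-yl)oxy]-4,6-bis[(triisopropylsilyl)oxy]phenyl}acetate | C=C(C)COc1cc(O[Si](C(C)C)(C(C)C)C(C)C)cc(O[Si](C(C)C)(C(C)C)C(C)C)c1CC(=O)OC | intermediate
8 | methyl 2-diazo-2-{2-[(2-methylprop-2-en-1-yl)oxy]-4,6-bis[(triisopropylsilyl)oxy]phenyl}acetate | C=C(C)COc1cc(O[Si](C(C)C)(C(C)C)C(C)C)cc(O[Si](C(C)C)(C(C)C)C(C)C)c1C(=[N+]=[N-])C(=O)OC | intermediate
9 | methyl (2R,3S)-2-(prop-1-en-2-yl)-4,6-bis[(triisopropylsilyl)oxy]-2,3-dihydrobenzofuran-3-carboxylate (cis) | C=C(C)[C@H]1[C@@H](C(=O)OC)c2c(O[Si](C(C)C)(C(C)C)C(C)C)cc(O[Si](C(C)C)(C(C)C)C(C)C)cc2O1 | intermediate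
10 | methyl (2R,3S)-4,6-dihydroxy-2-(prop-1-en-2-yl)-2,3-dihydrobenzofuran-3-carboxylate | C=C(C)[C@H]1[C@@H](C(=O)OC)c2c(O)cc(O)cc2O1 | intermediate (not isolated)
11 | (2R,3R)-4,6-dihydroxy-2-(prop-1-en-2-yl)-2,3-dihydrobenzofuran-3-carboxylic acid (trans) | C=C(C)[C@H]1[C@H](C(=O)O)c2c(O)cc(O)cc2O1 | intermediate
12 | methoxymethyl (2R,3R)-4,6-bis(methoxymethoxy)-2-(prop-1-en-2-yl)-2,3-dihydrobenzofuran-3-carboxylate | C=C(C)[C@H]1[C@H](C(=O)OCOC)c2c(OCOC)cc(OCOC)cc2O1 | intermediate (not isolated)
13 | (2R,3R)-4,6-bis(methoxymethoxy)-2-(prop-1-en-2-yl)-2,3-dihydrobenzofuran-3-carboxylic acid | C=C(C)[C@H]1[C@H](C(=O)O)c2c(OCOC)cc(OCOC)cc2O1 | intermediate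
14 | 2-thioxopyridin-1(2H)-yl (2R,3R)-4,6-bis(methoxymethoxy)-2-(prop-1-en-2-yl)-2,3-dihydrobenzofuran-3-carboxylate | C=C(C)[C@H]1[C@H](C(=O)ON3C=CC=CC3=S)c2c(OCOC)cc(OCOC)cc2O1 | intermediate (not isolated)
15 | (R)-4,6-bis(methoxymethoxy)-2-(prop-1-en-2-yl)-2,3-dihydrobenzofuran | C=C(C)[C@H]1Cc2c(OCOC)cc(OCOC)cc2O1 | intermediate
16 | (R)-2-methylbutanoic acid | CC[C@@H](C)C(=O)O | starting material
17 | (R)-1-(1H-imidazol-1-yl)-2-methylbutan-1-one | CC[C@@H](C)C(=O)n1ccnc1 | intermediate (not isolated)
18 | (R)-N-methoxy-N,2-dimethylbutanamide | CC[C@@H](C)C(=O)N(C)OC | intermediate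
19 | [(R)-4,6-bis(methoxymethoxy)-2-(prop-1-en-2-yl)-2,3-dihydrobenzofuran-5-yl]lithium | C=C(C)[C@H]1Cc2c(OCOC)c([Li])c(OCOC)cc2O1 | intermediate (not isolated)
20 | (R)-1-[(R)-4,6-bis(methoxymethoxy)-2-(prop-1-en-2-yl)-2,3-dihydrobenzofuran-5-yl]-2-methylbutan-1-one | C=C(C)[C@H]1Cc2c(OCOC)c(C(=O)[C@H](C)CC)c(OCOC)cc2O1 | intermediate
21 | (R)-1-[(R)-4,6-dihydroxy-2-(prop-1-en-2-yl)-2,3-dihydrobenzofuran-5-yl]-2-methylbutan-1-one | C=C(C)[C@H]1Cc2c(O)c(C(=O)[C@H](C)CC)c(O)cc2O1 | intermediate
22 | pentan-3-one | CCC(=O)CC | starting material
23 | (Z)-trimethyl(pent-2-en-3-yloxy)silane | C/C=C(/CC)O[Si](C)(C)C | intermediate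
24 | malonyl dichloride | O=C(Cl)CC(=O)Cl | starting material
25 | 6-ethyl-4-hydroxy-5-methyl-2H-pyran-2-one | CCc1oc(=O)cc(O)c1C | intermediate
26 | (R)-1-{(R)-7-[(dimethylamino)methyl]-4,6-dihydroxy-2-(prop-1-en-2-yl)-2,3-dihydrobenzofuran-5-yl}-2-methylbutan-1-one (formed as its hydroiodide) | C=C(C)[C@H]1Cc2c(O)c(C(=O)[C@H](C)CC)c(O)c(CN(C)C)c2O1 | intermediate (not isolated)
27 | (R)-6-ethyl-4-hydroxy-3-({(R)-4,6-dihydroxy-5-[(R)-2-methylbutanoyl]-2-(prop-1-en-2-yl)-2,3-dihydrobenzofuran-7-yl}methyl)-5-methyl-2H-pyran-2-one | C=C(C)[C@H]1Cc2c(O)c(C(=O)[C@H](C)CC)c(O)c(Cc3c(O)c(C)c(CC)oc3=O)c2O1 | target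

## Step count and least certain steps

Total: 14 steps. Longest linear sequence: 11 steps (steps 1–8, 10, 11, 14); steps 9 and 12–13 are side branches.

**Step 5 (key step).** The most likely failure is addition of the carbene across the methallyl double bond (cyclopropanation) in competition with C–H insertion, or weak discrimination between the two OCH2 hydrogens because the carbene carbon is flanked by two ortho substituents. Fallback: set C2 by an asymmetric Tsuji–Trost allylic etherification, setting out from 3 and returning at 15. Lactone 3 is protected with MOMCl and i-Pr2NEt to give 4,6-bis(methoxymethoxy)benzofuran-2(3H)-one F1. DIBAL at −78 °C reduces it to the lactol 4,6-bis(methoxymethoxy)-2,3-dihydrobenzofuran-2-ol F2. Wittig reaction with ethyl 2-(triphenylphosphoranylidene)propanoate under neutral conditions gives ethyl (E)-4-[2-hydroxy-4,6-bis(methoxymethoxy)phenyl]-2-methylbut-2-enoate F3. DIBAL reduces the ester to (E)-2-(4-hydroxy-3-methylbut-2-en-1-yl)-3,5-bis(methoxymethoxy)phenol F4. Methyl chloroformate and pyridine at 0 °C acylate the primary allylic hydroxyl in preference to the neutral phenol, giving (E)-4-[2-hydroxy-4,6-bis(methoxymethoxy)phenyl]-2-methylbut-2-en-1-yl methyl carbonate F5. Pd2(dba)3 with the appropriate enantiomer of the trans-1,2-diaminocyclohexane bis(2-diphenylphosphinobenzamide) ligand then ionises the carbonate, and the phenol closes on the internal allyl terminus to give 15 directly, with no C3 substituent to remove.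

**Step 4.** Diazo transfer may stall because the benzylic CH2 is shielded by two ortho substituents and the electron-rich ring lowers its acidity. Fallback: a Bamford–Stevens entry from 7 back to 8. The potassium enolate of 7 (KHMDS) is hydroxylated with 2-(phenylsulfonyl)-3-phenyloxaziridine to methyl 2-hydroxy-2-{2-[(2-methylprop-2-en-1-yl)oxy]-4,6-bis[(triisopropylsilyl)oxy]phenyl}acetate F6. Dess–Martin periodinane oxidises it to methyl 2-oxo-2-{2-[(2-methylprop-2-en-1-yl)oxy]-4,6-bis[(triisopropylsilyl)oxy]phenyl}acetate F7. Condensation with tosylhydrazide gives methyl 2-{2-[(2-methylprop-2-en-1-yl)oxy]-4,6-bis[(triisopropylsilyl)oxy]phenyl}-2-(2-tosylhydrazinylidene)acetate F8, and DBU eliminates sulfinate to give 8.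

**Step 8.** The stabilised benzylic C3 radical may take hydrogen from the thiol too slowly, so that recombination with the pyridylthio fragment or a 1,2-vinyl shift through a cyclopropylcarbinyl radical competes. Fallback: a non-radical excision from 13 back to 15. LiAlH4 reduces 13 to [(2R,3S)-4,6-bis(methoxymethoxy)-2-(prop-1-en-2-yl)-2,3-dihydrobenzofuran-3-yl]methanol F9. Dess–Martin periodinane gives (2R,3R)-4,6-bis(methoxymethoxy)-2-(prop-1-en-2-yl)-2,3-dihydrobenzofuran-3-carbaldehyde F10. Stoichiometric RhCl(PPh3)3 in hot toluene decarbonylates it to 15; the trans arrangement keeps the formyl group away from the isopropenyl group and so disfavours intramolecular hydroacylation.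

**Step 10.** Acyl transfer from the α-branched amide to the doubly ortho-substituted aryllithium may be incomplete, with deprotonation of the amide taking over. Fallback: addition to an aldehyde and oxidation, from 15 and 18 back to 20. DIBAL reduces 18 to (R)-2-methylbutanal F11, used at once at low temperature. Aryllithium 19 adds to it to give (2R)-1-[(R)-4,6-bis(methoxymethoxy)-2-(prop-1-en-2-yl)-2,3-dihydrobenzofuran-5-yl]-2-methylbutan-1-ol F12 as a mixture of carbinol epimers, and Dess–Martin periodinane oxidises both to 20.

**Step 14.** Directionality may be lost through amine exchange between the two partners, giving symmetrical methylene dimers, or the ketone α-centre may epimerise on warming with amine. Fallback: a reductive Knoevenagel alkylation from 21 back to 27. Vilsmeier–Haack formylation (POCl3, DMF) at C7 gives (R)-4,6-dihydroxy-5-[(R)-2-methylbutanoyl]-2-(prop-1-en-2-yl)-2,3-dihydrobenzofuran-7-carbaldehyde F13. Condensation with 25 in the presence of a Hantzsch ester and catalytic (S)-proline forms the alkylidene pyrandione and reduces it in the same flask to 27.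

## Further compounds

F1 | step 5 | 4,6-bis(methoxymethoxy)benzofuran-2(3H)-one | O=C1Cc2c(OCOC)cc(OCOC)cc2O1
F2 | step 5 | 4,6-bis(methoxymethoxy)-2,3-dihydrobenzofuran-2-ol | OC1Cc2c(OCOC)cc(OCOC)cc2O1
F3 | step 5 | ethyl (E)-4-[2-hydroxy-4,6-bis(methoxymethoxy)phenyl]-2-methylbut-2-enoate | CCOC(=O)/C(C)=C/Cc1c(O)cc(OCOC)cc1OCOC
F4 | step 5 | (E)-2-(4-hydroxy-3-methylbut-2-en-1-yl)-3,5-bis(methoxymethoxy)phenol | OC/C(C)=C/Cc1c(O)cc(OCOC)cc1OCOC
F5 | step 5 | (E)-4-[2-hydroxy-4,6-bis(methoxymethoxy)phenyl]-2-methylbut-2-en-1-yl methyl carbonate | COC(=O)OC/C(C)=C/Cc1c(O)cc(OCOC)cc1OCOC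
F6 | step 4 | methyl 2-hydroxy-2-{2-[(2-methylprop-2-en-1-yl)oxy]-4,6-bis[(triisopropylsilyl)oxy]phenyl}acetate | C=C(C)COc1cc(O[Si](C(C)C)(C(C)C)C(C)C)cc(O[Si](C(C)C)(C(C)C)C(C)C)c1C(O)C(=O)OC
F7 | step 4 | methyl 2-oxo-2-{2-[(2-methylprop-2-en-1-yl)oxy]-4,6-bis[(triisopropylsilyl)oxy]phenyl}acetate | C=C(C)COc1cc(O[Si](C(C)C)(C(C)C)C(C)C)cc(O[Si](C(C)C)(C(C)C)C(C)C)c1C(=O)C(=O)OC
F8 | step 4 | methyl 2-{2-[(2-methylprop-2-en-1-yl)oxy]-4,6-bis[(triisopropylsilyl)oxy]phenyl}-2-(2-tosylhydrazinylidene)acetate | C=C(C)COc1cc(O[Si](C(C)C)(C(C)C)C(C)C)cc(O[Si](C(C)C)(C(C)C)C(C)C)c1C(=NNS(=O)(=O)c2ccc(C)cc2)C(=O)OC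
F9 | step 8 | [(2R,3S)-4,6-bis(methoxymethoxy)-2-(prop-1-en-2-yl)-2,3-dihydrobenzofuran-3-yl]methanol | C=C(C)[C@H]1[C@H](CO)c2c(OCOC)cc(OCOC)cc2O1
F10 | step 8 | (2R,3R)-4,6-bis(methoxymethoxy)-2-(prop-1-en-2-yl)-2,3-dihydrobenzofuran-3-carbaldehyde | C=C(C)[C@H]1[C@H](C=O)c2c(OCOC)cc(OCOC)cc2O1
F11 | step 10 | (R)-2-methylbutanal | CC[C@@H](C)C=O
F12 | step 10 | (2R)-1-[(R)-4,6-bis(methoxymethoxy)-2-(prop-1-en-2-yl)-2,3-dihydrobenzofuran-5-yl]-2-methylbutan-1-ol | C=C(C)[C@H]1Cc2c(OCOC)c(C(O)[C@H](C)CC)c(OCOC)cc2O1
F13 | step 14 | (R)-4,6-dihydroxy-5-[(R)-2-methylbutanoyl]-2-(prop-1-en-2-yl)-2,3-dihydrobenzofuran-7-carbaldehyde | C=C(C)[C@H]1Cc2c(O)c(C(=O)[C@H](C)CC)c(O)c(C=O)c2O1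
A1 | alternative 1 | (R)-1-[(R)-4,6-di-tert-butoxy-2-(prop-1-en-2-yl)-2,3-dihydrobenzofuran-5-yl]-2-methylbutan-1-one | C=C(C)[C@H]1Cc2c(OC(C)(C)C)c(C(=O)[C@H](C)CC)c(OC(C)(C)C)cc2O1
A2 | alternative 1 | (R)-1-tert-butoxy-4-(ethynyloxy)-5-methylhex-5-en-1-yne | C=C(C)[C@@H](CC#COC(C)(C)C)OC#C
A3 | alternative 1 | (R)-1-tert-butoxy-4-methylhex-1-yn-3-one | CC[C@@H](C)C(=O)C#COC(C)(C)C
A4 | alternative 2 | (R)-6-ethyl-4-hydroxy-3-{[6-hydroxy-4-(methoxymethoxy)-2-(prop-1-en-2-yl)-2,3-dihydrobenzofuran-7-yl]methyl}-5-methyl-2H-pyran-2-one | C=C(C)[C@H]1Cc2c(OCOC)cc(O)c(Cc3c(O)c(C)c(CC)oc3=O)c2O1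
A5 | alternative 2 | (R)-configured 3,4-dihydrocoumarin annulated across O6 and C7 of 4-(methoxymethoxy)-2-(prop-1-en-2-yl)-2,3-dihydrobenzofuran | C=C(C)[C@H]1Cc2c(OCOC)cc3OC(=O)CCc3c2O1
A6 | alternative 2 | 6-ethyl-2,2,5-trimethyl-4H-1,3-dioxin-4-one | CCC1=C(C)C(=O)OC(C)(C)O1
A7 | alternative 3 | (R)-4,6-bis(methoxymethoxy)-7-[(methoxymethoxy)methyl]-2-[2-(triethylsilyloxy)propan-2-yl]-2,3-dihydrobenzofuran | CC(C)(O[Si](CC)(CC)CC)[C@H]1Cc2c(OCOC)cc(OCOC)c(COCOC)c2O1
A8 | alternative 3 | (R)-2-[2-(triethylsilyloxy)propan-2-yl]oxirane | CC(C)(O[Si](CC)(CC)CC)[C@H]1CO1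
A9 | alternative 3 | 1-iodo-3,5-bis(methoxymethoxy)-2-[(methoxymethoxy)methyl]benzene | COCOCc1c(I)cc(OCOC)cc1OCOC
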